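**Plan**
- The first cut is the C(=O)–CH2 bond of the C8 side chain, read as the retron of an alkene hydroacylation: the formyl C–H of an 8-formylchroman-2-one adds across the vinyl group of 4-methoxystyrene, with no co-product.
- The feature that allows this is the free C7–OH ortho to the C8 carbonyl on the benzo ring (a salicylaldehyde unit). It holds Rh in a five-membered O,C-acyl chelate, so the two halves can be joined last, with all phenols free.
- The next cuts are C8–CHO (electrophilic formylation; C8 is para to the C5 oxygen) and C4–Ph (conjugate arylation of the coumarin C3=C4 bond).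
- Forward: the lactone ring is present from the start in 5,7-dimethoxycoumarin, which fixes the lactone oxygen. Then C4–Ph, C8–CHO, O-demethylation and chain attachment follow in that order.
- The single stereocentre (C4, S) comes from catalyst control in the Rh/(S)-SEGPHOS 1,4-addition; no later step touches it.

Key step: step 4

Remark: the 4S sense of the Rh/(S)-SEGPHOS addition is assigned by analogy with simpler coumarins; should the adduct prove to be 4R, (R)-SEGPHOS is used and nothing else changes.

**Route**

Step 1
Reactants: 1 5,7-dimethoxycoumarin; 2 phenylboronic acid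
Product: 3 (4S)-5,7-dimethoxy-4-phenylchroman-2-one
Conditions: Rh(acac)(C2H4)2 (3 mol %), (S)-SEGPHOS (3.3 mol %), 2 (5 equiv), 1,4-dioxane/H2O 10:1, 60 °C
Reagents that add atoms: none
Why: Hayashi–Miyaura Rh-catalysed asymmetric 1,4-addition of an arylboronic acid to a coumarin: the (S)-SEGPHOS-bound phenyl–Rh(I) species carbometalates the cis-locked C3=C4 enoate on one enantioface and water protonates the oxa-π-allyl, so the C4 stereocentre (S) is set by the ligand while the lactone oxygen stays where the coumarin had it.

Step 2
Reactants: 3 (4S)-5,7-dimethoxy-4-phenylchroman-2-one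
Product: 5 (4S)-5,7-dimethoxy-2-oxo-4-phenylchroman-8-carbaldehyde, via α-chloro ether 4 (not isolated)
Conditions: Cl2CHOMe (1.5 equiv), TiCl4 (2.2 equiv), CH2Cl2, −20 to 0 °C; then ice/1 M HCl
Reagents that add atoms: dichloromethyl methyl ether COC(Cl)Cl; water O
Why: Rieche formylation (Friedel–Crafts type): C8 is para to the C5 methoxy and ortho to the C7 methoxy group, the reactive position of a resorcinol dimethyl ether, whereas C6 lies between both methoxy groups, so the TiCl4-activated electrophile should enter at C8 and the deactivated product should not react twice; the lactone and the C4 stereocentre are inert to the Lewis acid at or below 0 °C.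

Step 3
Reactants: 5 (4S)-5,7-dimethoxy-2-oxo-4-phenylchroman-8-carbaldehyde
Product: 6 (4S)-5,7-dihydroxy-2-oxo-4-phenylchroman-8-carbaldehyde
Conditions: BBr3 (5 equiv), CH2Cl2, −78 °C to rt; then ice-water
Reagents that add atoms: none
Why: Lewis acid-mediated cleavage of aryl methyl ethers (BBr3): bromide attacks the methyl carbon of each O-boron adduct, the aryl lactone has no alkyl C–O bond to cleave in this way and stays closed on the same oxygen, and the formyl group and the non-acidic C4 stereocentre are returned unchanged on hydrolysis.

Step 4
Reactants: 6 (4S)-5,7-dihydroxy-2-oxo-4-phenylchroman-8-carbaldehyde; 7 4-methoxystyrene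
Product: 8 (4S)-5,7-dihydroxy-8-[3-(4-methoxyphenyl)propanoyl]-4-phenylchroman-2-one (target)
Conditions: [Rh(cod)OMe]2 (2.5 mol %), bulky BINOL-derived phosphoramidite (10 mol %), K3PO4 (10 mol %), 7 (3 equiv), dry 1,4-dioxane, 70 °C
Reagents that add atoms: none
Why: The Rh(I) methoxide exchanges with the C7 phenol, and the aryloxide delivers the metal to the adjacent C8 formyl C–H bond; oxidative addition gives a five-membered O,C-chelated acyl–Rh(III) hydride that resists CO extrusion, and reversible insertion of the vinyl group of 7 into Rh–H followed by C–C reductive elimination from the primary alkyl forms the C(=O)–CH2 bond. The closest known reaction type is the Rh-catalysed chelation-assisted intermolecular hydroacylation of terminal alkenes with salicylaldehydes, which gives linear 2-hydroxyaryl ketones. No ring is closed and no stereocentre is created, and the C4 stereocentre is remote from the metal and not acidic, so it is not at risk. The selectivity needed is linear over branched (anti-Markovnikov); it should be secured by the reversibility of hydrometalation together with the bulky ligand, which disfavours reductive elimination from the secondary benzylic alkyl next to the doubly ortho-substituted aroyl group. Chemoselectivity follows from the fact that only the C7 oxygen can form the chelate, so the C5–OH and the aryl lactone should be spectators under catalytic weak base in a dry medium.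

**Compound list**

1 | 5,7-dimethoxycoumarin (5,7-dimethoxy-2H-chromen-2-one) | COc1cc(OC)c2ccc(=O)oc2c1 | starting material
2 | phenylboronic acid | OB(O)c1ccccc1 | starting material
3 | (4S)-5,7-dimethoxy-4-phenylchroman-2-one | COc1cc(OC)c2c(c1)OC(=O)C[C@H]2c1ccccc1 | intermediate
4 | (4S)-8-[chloro(methoxy)methyl]-5,7-dimethoxy-4-phenylchroman-2-one (either configuration at the new carbon; not isolated) | COc1cc(OC)c2c(c1C(Cl)OC)OC(=O)C[C@H]2c1ccccc1 | intermediate
5 | (4S)-5,7-dimethoxy-2-oxo-4-phenylchroman-8-carbaldehyde | COc1cc(OC)c2c(c1C=O)OC(=O)C[C@H]2c1ccccc1 | intermediate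
6 | (4S)-5,7-dihydroxy-2-oxo-4-phenylchroman-8-carbaldehyde | O=Cc1c(O)cc(O)c2c1OC(=O)C[C@H]2c1ccccc1 | intermediate
7 | 4-methoxystyrene (1-ethenyl-4-methoxybenzene) | C=Cc1ccc(OC)cc1 | starting material
8 | (4S)-5,7-dihydroxy-8-[3-(4-methoxyphenyl)propanoyl]-4-phenylchroman-2-one | COc1ccc(CCC(=O)c2c(O)cc(O)c3c2OC(=O)C[C@H]3c2ccccc2)cc1 | target

**Count**

Total steps: 4. Longest linear sequence: 4 steps (1 → 3 → 5 → 6 → 8).

**Steps most likely to fail**

1. Step 4. What may go wrong: insertion of the styrene in the Markovnikov sense and reductive elimination from the benzylic alkyl (branched ketone), decarbonylation of the acyl–rhodium hydride, or base-mediated opening of the aryl lactone and re-closure on the other ortho oxygen. The fallback sets out from 6 and comes back at 8. Both phenols of 6 are silylated (TBSCl, imidazole, DMF) to give (4S)-5,7-bis(tert-butyldimethylsilyloxy)-2-oxo-4-phenylchroman-8-carbaldehyde F1. One equivalent of 4-methoxyphenethylmagnesium bromide F2, made from 4-methoxyphenethyl bromide and Mg in THF, is added at −78 °C, where the aldehyde should react well before the aryl lactone; NH4Cl quench gives (4S)-5,7-bis(tert-butyldimethylsilyloxy)-8-[1-hydroxy-3-(4-methoxyphenyl)propyl]-4-phenylchroman-2-one F3 as a mixture of carbinol epimers. Dess–Martin oxidation gives (4S)-5,7-bis(tert-butyldimethylsilyloxy)-8-[3-(4-methoxyphenyl)propanoyl]-4-phenylchroman-2-one F4, and HF·pyridine in THF removes both silyl groups to give 8. The same C(=O)–CH2 bond is thus made by polar 1,2-addition and oxidation instead of C–H activation.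

2. Step 2. What may go wrong: competing attack of the electrophile at C6 between the two methoxy groups, or a second formylation. The fallback sets out from 3 and comes back at 5. Lactone 3 is opened with pyrrolidine (THF, rt) to (3S)-3-(2-hydroxy-4,6-dimethoxyphenyl)-3-phenyl-1-(pyrrolidin-1-yl)propan-1-one F5, whose only free phenol has a single open ortho position, the future C8. Magnesium-mediated ortho-formylation (MgCl2, Et3N, paraformaldehyde, MeCN, reflux), which is confined to the position ortho to the phenoxide, gives (3S)-3-(3-formyl-2-hydroxy-4,6-dimethoxyphenyl)-3-phenyl-1-(pyrrolidin-1-yl)propan-1-one F6. TsOH in toluene at 110 °C closes the lactone on that same phenol with loss of pyrrolidine and gives 5.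

3. Step 1. What may go wrong: slow carbometalation of the electron-rich enoate next to the C5 methoxy group, so that protodeboronation consumes the boronic acid, or erosion of facial selectivity by the same peri substituent. The fallback sets out from 1 (with 2) and comes back at 3. Oxidative Heck arylation of 1 with 2 (Pd(OAc)2, 1,10-phenanthroline, O2, DMF, 80 °C) gives 5,7-dimethoxy-4-phenylcoumarin F7. Copper hydride asymmetric conjugate reduction (Cu(OAc)2, the DTBM-SEGPHOS enantiomer that delivers hydride to give 4S, PMHS in limited amount, t-BuOH, toluene) gives 3. The stereocentre is then set by hydride delivery to a tetrasubstituted-carbon precursor instead of aryl delivery.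

**Further compounds**

F1 | step 4 | (4S)-5,7-bis(tert-butyldimethylsilyloxy)-2-oxo-4-phenylchroman-8-carbaldehyde | CC(C)(C)[Si](C)(C)Oc1cc(O[Si](C)(C)C(C)(C)C)c2c(c1C=O)OC(=O)C[C@H]2c1ccccc1
F2 | step 4 | 4-methoxyphenethylmagnesium bromide | COc1ccc(CC[Mg]Br)cc1
F3 | step 4 | (4S)-5,7-bis(tert-butyldimethylsilyloxy)-8-[1-hydroxy-3-(4-methoxyphenyl)propyl]-4-phenylchroman-2-one (both carbinol epimers) | COc1ccc(CCC(O)c2c(O[Si](C)(C)C(C)(C)C)cc(O[Si](C)(C)C(C)(C)C)c3c2OC(=O)C[C@H]3c2ccccc2)cc1
F4 | step 4 | (4S)-5,7-bis(tert-butyldimethylsilyloxy)-8-[3-(4-methoxyphenyl)propanoyl]-4-phenylchroman-2-one | COc1ccc(CCC(=O)c2c(O[Si](C)(C)C(C)(C)C)cc(O[Si](C)(C)C(C)(C)C)c3c2OC(=O)C[C@H]3c2ccccc2)cc1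
F5 | step 2 | (3S)-3-(2-hydroxy-4,6-dimethoxyphenyl)-3-phenyl-1-(pyrrolidin-1-yl)propan-1-one | O=C(N1CCCC1)C[C@H](c1c(O)cc(OC)cc1OC)c1ccccc1
F6 | step 2 | (3S)-3-(3-formyl-2-hydroxy-4,6-dimethoxyphenyl)-3-phenyl-1-(pyrrolidin-1-yl)propan-1-one | O=C(N1CCCC1)C[C@H](c1c(O)c(C=O)c(OC)cc1OC)c1ccccc1
F7 | step 1 | 5,7-dimethoxy-4-phenylcoumarin | COc1cc(OC)c2c(-c3ccccc3)cc(=O)oc2c1
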